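If each step takes one partner and runs first order in it, c(partner) multiplies the making and the using up of single product alike, so the crest stands at one ratio c(starting material)/c(single product), the selectivity factor.

| flask | starting material | partner | remark | time |
|---|---|---|---|---|
| Monday's | 0.20 M | 3.5 equiv | run made earlier |  |
| Wednesday's | 0.20 M | 5.5 equiv | run made earlier |  |
| flask | 0.20 M | 2.50 equiv |  | 30 min |

| run | time / min | single product / % | starting material / % |
|---|---|---|---|
| Monday's | 4.00 | 9.9 | 87.6 |
| Monday's | 8.00 | 13.0 | 75.3 |
| Monday's | 15.0 | 11.1 | 59.4 |
| Monday's | 40.0 | 7.1 | 30.4 |
| Wednesday's | 4.00 | 13.1 | 78.2 |
| Wednesday's | 8.00 | 12.0 | 63.8 |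
| Wednesday's | 15.0 | 10.5 | 41.3 |
| Wednesday's | 40.0 | 1.2 | 13.7 |

(each reading ± 1 percentage point)

- time, not beyond 30 min, at which the flask holds most single product
- the amount of single product, in percent of the starting material charged, at that time
- the first time at which single product reaches 8.4%, in the same percent, in min

- the earlier runs were read with a standard deviation of 1 percentage point

This reckoning takes Monday's highest reading as the crest, which puts that ratio at 5.79, with the scatter of the readings. A crest then comes with 69.3% of the starting material left and 12.0% single product. Monday's reading at 15.0 min, with a mean c(partner) of 0.630 M, gives a rate constant of 0.0551 /M/min. The way to a crest therefore costs 399 M·s, the crest exposure: c(partner) summed over time up to the crest.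

This flask starts by losing starting material at 0.00551 M/min. Up to the crest, the fall of starting material slows that rate to 69.3% and the fall of partner to 80.2%, together to 55.6%. Partner's own rate at the crest is 1.11 times its starting rate, so its fall is close to straight and the mean of its two ends can replace the curve. That mean is 0.451 M, which spends the exposure in 14.8 min, earlier than 30 min, so this reckoning puts the end of this flask past its crest.

The forecast, reading the product as “an intermediate consumed faster than it forms”, differs from this reckoning: 17 min and 13.4%, with the asked level reached at 5 min.

The flask crests at 14.2 min with 11.9% and reaches the asked level at 4.62 min, so the forecast's time is long by a factor of 1.20. At the crest, over-reaction product already stands at 18.6%, more than single product. With partner in this flask at 80.3% of its charge at 14.2 min, the mean of its two ends puts the exposure up to that time at 385 M·s, against the 399 M·s reckoned from Monday's readings.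

    starting material + partner → single product (k = 0.0570 /M/min)
    partner + single product → bis adduct (k = 0.00150 /M/min)
    partner + single product → over-reaction product (k = 0.330 /M/min)

A neighbour with 0.12 M of starting material and the same equivalents is reckoned to spend the crest exposure in 24.6 min, inside 30 min. Computed, it reaches 11.9% and still holds 11.7% at the end.

The numbers in the tables were generated by integration on assumed constants; the scatter is artificial.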